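**Plan**
- Retrosynthesis: pyranone B is opened at O1–C2 and C4–C4a (propiolate ester, then hydroarylation). Benzene ring B is then cut at C8a–C4a, C5–C6 and C8–C8a into a 4-aryloxy-3-benzyloxycyclobutenone and (triisopropylsilyloxy)acetylene. The cyclobutenone is cut into an aryloxyketene and benzyl ethynyl ether.
- Enabling feature: the benzene ring of coumarin unit B bears oxygen on C8a, C8 (the diaryl ether), C7 and C5 and hydrogen on C6. This is the pattern a 4-aryloxy-3-alkoxycyclobutenone and a terminal siloxyalkyne deliver, with O–C8a as the only free hydroxyl.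
- Forward order: coumarin unit A is bought as daphnetin; the future C8 is attached by O-alkylation; the four-membered ring comes from a ketene–ynol ether [2+2]; benzene ring B is grown by the benzannulation; pyranone B is closed last; silyl and benzyl groups are then removed.
- Stereochemistry: the target has no stereocentre; the single centre of the cyclobutenone is racemic and disappears on aromatization.

Key step: step 9

Remark: (triisopropylsilyloxy)acetylene is assumed not to be a catalogue compound and is made in step 8; the enol ether geometry of the transient ketenes 19–21 is left open because both isomers lead to 23.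

**Step 1**
Reactants: 1 daphnetin (7,8-dihydroxy-2H-chromen-2-one)
Product: 2 8-hydroxy-7-methoxy-2H-chromen-2-one
Conditions: MeI (1.05 equiv), Li2CO3, DMF, 40 °C
Reagents that add atoms: iodomethane, CI
Why: Williamson etherification of the more acidic phenol, since the 7-OH is para to C4a and conjugated with the lactone carbonyl, so its phenoxide forms first under a weak base and takes the single equivalent of MeI.

**Step 2**
Reactants: 2 8-hydroxy-7-methoxy-2H-chromen-2-one; 3 tert-butyl bromoacetate
Product: 4 tert-butyl 2-[(7-methoxy-2-oxo-2H-chromen-8-yl)oxy]acetate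
Conditions: K2CO3, DMF, rt to 50 °C
Reagents that add atoms: none
Why: Williamson alkylation of the remaining phenoxide by a primary α-bromo ester (SN2) should tolerate the two flanking oxygen substituents, and the tert-butyl ester avoids a later saponification next to the lactone.

**Step 3**
Reactants: 4 tert-butyl 2-[(7-methoxy-2-oxo-2H-chromen-8-yl)oxy]acetate
Product: 5 2-[(7-methoxy-2-oxo-2H-chromen-8-yl)oxy]acetic acid
Conditions: TFA, CH2Cl2, rt
Reagents that add atoms: none
Why: Acidolysis of the tert-butyl ester with loss of isobutene leaves the lactone, the methyl ether and the aryl alkyl ether untouched.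

**Step 4**
Reactants: 5 2-[(7-methoxy-2-oxo-2H-chromen-8-yl)oxy]acetic acid
Product: 6 2-[(7-methoxy-2-oxo-2H-chromen-8-yl)oxy]acetyl chloride
Conditions: (COCl)2, DMF (cat.), CH2Cl2, 0 °C to rt; concentrate
Reagents that add atoms: oxalyl chloride, O=C(Cl)C(=O)Cl
Why: Standard acid chloride formation through chloroiminium (Vilsmeier-type) activation under non-basic conditions that the lactone tolerates.

**Step 5**
Reactants: 7 benzyl alcohol; 8 trichloroethylene
Product: 10 benzyl (E)-1,2-dichlorovinyl ether, via dichloroacetylene 9 (not isolated)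
Conditions: KH, THF, 0 °C; then trichloroethylene, −50 °C to rt
Reagents that add atoms: none
Why: Base-induced loss of HCl from trichloroethylene gives dichloroacetylene 9 in the flask, and anti addition of potassium benzyloxide followed by protonation gives the E-dichlorovinyl ether (the established trichloroethylene entry to ynol ether precursors).

**Step 6**
Reactants: 10 benzyl (E)-1,2-dichlorovinyl ether
Product: 13 benzyl ethynyl ether, via benzyl chloroethynyl ether 11 (not isolated), via lithium (benzyloxy)acetylide 12 (not isolated)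
Conditions: n-BuLi (2.4 equiv), THF, −78 to −40 °C; then MeOH, −78 °C
Reagents that add atoms: none
Why: Dehydrochlorination gives chloroalkyne 11, chlorine–lithium exchange gives acetylide 12 and cold protonation releases the terminal ynol ether (the elimination/halogen–metal exchange route to alkoxyacetylenes), which is kept cold and used at once because benzyl ynol ethers rearrange sigmatropically on warming.

**Step 7**
Reactants: 6 2-[(7-methoxy-2-oxo-2H-chromen-8-yl)oxy]acetyl chloride; 13 benzyl ethynyl ether
Product: 15 3-(benzyloxy)-4-[(7-methoxy-2-oxo-2H-chromen-8-yl)oxy]cyclobut-2-en-1-one (racemic), via aryloxyketene 14 (not isolated)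
Conditions: Et3N, 13 (2 equiv), CH2Cl2, 0 °C to rt, slow addition of 6
Reagents that add atoms: none
Why: Dehydrochlorination of 6 gives aryloxyketene 14, which should undergo the thermal ketene–ynol ether [2+2] cycloaddition with its carbonyl carbon bonding to the nucleophilic CH terminus of 13, placing benzyloxy on C3 and aryloxy on C4, while slow addition into excess 13 suppresses ketene dimerization.

**Step 8**
Reactants: 16 3-phenylisoxazole
Product: 18 (triisopropylsilyloxy)acetylene, via lithium ethynolate 17 (not isolated)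
Conditions: n-BuLi (1.0 equiv), THF, −78 to −50 °C; then TIPSOTf, −78 to 0 °C
Reagents that add atoms: triisopropylsilyl trifluoromethanesulfonate, CC(C)[Si](OS(=O)(=O)C(F)(F)F)(C(C)C)C(C)C
Why: Removal of the C5 proton triggers the known base-induced fragmentation of a 5-unsubstituted isoxazole (N–O and C3–C4 cleavage) to benzonitrile and ynolate 17, and the hard, bulky silyl triflate should then silylate the ynolate on oxygen as in the usual preparation of triisopropylsilyl ynol ethers.

**Step 9**
Reactants: 15 3-(benzyloxy)-4-[(7-methoxy-2-oxo-2H-chromen-8-yl)oxy]cyclobut-2-en-1-one; 18 (triisopropylsilyloxy)acetylene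
Product: 23 8-[2-(benzyloxy)-6-hydroxy-4-(triisopropylsilyloxy)phenoxy]-7-methoxy-2H-chromen-2-one, via vinylketene 19 (not isolated), via 4-vinylcyclobutenone 20 (not isolated), via dienylketene 21 (not isolated), via cyclohexadienone 22 (not isolated)
Conditions: 18 (2 equiv), toluene (0.05 M), 80 °C then 110 °C, argon
Reagents that add atoms: none
Why: Danheiser benzannulation: thermal 4π electrocyclic opening of 15 gives vinylketene 19, whose carbonyl carbon is attacked by the unsubstituted carbon of 18 in a [2+2] cycloaddition to give 4-vinylcyclobutenone 20, a second 4π opening gives dienylketene 21, and 6π electrocyclization to dienone 22 followed by tautomerization gives phenol 23. The closest known cases are benzannulations of cyclobutenones, 3-oxygenated ones included, with trialkylsilyloxyalkynes to give resorcinol and phloroglucinol monoethers; the 4-aryloxy group is new only as a spectator, and as an oxygen donor on the breaking bond it should ease the first ring opening. Benzene ring B is closed by the 6π electrocyclic closure, which forms C8–C8a after the [2+2] has formed C8a–C4a and C5–C6. No stereocentre is created, and the racemic C4 of 15 becomes aromatic C8. The one selectivity needed is the regiochemistry that puts the silyloxy carbon meta to the new hydroxyl; the polarization of the ynol ether (nucleophilic CH terminus against the electrophilic ketene carbonyl) should secure it and leaves O–C8a as the only free hydroxyl, while excess 18 and dilution should keep the ketene from acylating the product phenol.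

**Step 10**
Reactants: 23 8-[2-(benzyloxy)-6-hydroxy-4-(triisopropylsilyloxy)phenoxy]-7-methoxy-2H-chromen-2-one; 24 propiolic acid
Product: 25 3-(benzyloxy)-2-[(7-methoxy-2-oxo-2H-chromen-8-yl)oxy]-5-(triisopropylsilyloxy)phenyl prop-2-ynoate
Conditions: DCC, DMAP (cat.), CH2Cl2, 0 °C
Reagents that add atoms: none
Why: Steglich-type carbodiimide esterification of the single free phenol at low temperature is a standard entry to aryl propiolates and leaves the silyl and benzyl ethers alone.

**Step 11**
Reactants: 25 3-(benzyloxy)-2-[(7-methoxy-2-oxo-2H-chromen-8-yl)oxy]-5-(triisopropylsilyloxy)phenyl prop-2-ynoate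
Product: 26 7-(benzyloxy)-8-[(7-methoxy-2-oxo-2H-chromen-8-yl)oxy]-5-(triisopropylsilyloxy)-2H-chromen-2-one
Conditions: Ph3PAuCl (5 mol %), AgSbF6 (5 mol %), CH2Cl2, rt
Reagents that add atoms: none
Why: Cationic monovalent gold activates the terminal alkyne for intramolecular 6-endo-dig hydroarylation (a known coumarin synthesis from aryl propiolates), and the only open ortho carbon, C4a, is activated by the ortho silyloxy and para benzyloxy groups, so pyranone B should close without a regiochemical choice.

**Step 12**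
Reactants: 26 7-(benzyloxy)-8-[(7-methoxy-2-oxo-2H-chromen-8-yl)oxy]-5-(triisopropylsilyloxy)-2H-chromen-2-one
Product: 27 7-(benzyloxy)-5-hydroxy-8-[(7-methoxy-2-oxo-2H-chromen-8-yl)oxy]-2H-chromen-2-one
Conditions: Bu4NF, AcOH, THF, 0 °C
Reagents that add atoms: none
Why: Fluoride-induced desilylation of the aryl silyl ether, driven by the Si–F bond, with AcOH buffering the phenoxide so that neither lactone is opened.

**Step 13**
Reactants: 27 7-(benzyloxy)-5-hydroxy-8-[(7-methoxy-2-oxo-2H-chromen-8-yl)oxy]-2H-chromen-2-one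
Product: 28 5,7-dihydroxy-8-[(7-methoxy-2-oxo-2H-chromen-8-yl)oxy]-2H-chromen-2-one (CNP0305396.0)
Conditions: BCl3, pentamethylbenzene, CH2Cl2, −78 °C; then MeOH
Reagents that add atoms: none
Why: Lewis acid debenzylation with a cation scavenger at −78 °C cleaves aryl benzyl ethers while sparing the aryl methyl ether, the lactones and the coumarin double bonds that hydrogenolysis would endanger.

**Compound list**
1 | daphnetin (7,8-dihydroxy-2H-chromen-2-one) | O=c1ccc2ccc(O)c(O)c2o1 | starting material
2 | 8-hydroxy-7-methoxy-2H-chromen-2-one | COc1ccc2ccc(=O)oc2c1O | intermediate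
3 | tert-butyl bromoacetate | CC(C)(C)OC(=O)CBr | starting material
4 | tert-butyl 2-[(7-methoxy-2-oxo-2H-chromen-8-yl)oxy]acetate | COc1ccc2ccc(=O)oc2c1OCC(=O)OC(C)(C)C | intermediate
5 | 2-[(7-methoxy-2-oxo-2H-chromen-8-yl)oxy]acetic acid | COc1ccc2ccc(=O)oc2c1OCC(=O)O | intermediate
6 | 2-[(7-methoxy-2-oxo-2H-chromen-8-yl)oxy]acetyl chloride | COc1ccc2ccc(=O)oc2c1OCC(Cl)=O | intermediate
7 | benzyl alcohol | OCc1ccccc1 | starting material
8 | trichloroethylene | ClC=C(Cl)Cl | starting material
9 | dichloroacetylene | ClC#CCl | intermediate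
10 | benzyl (E)-1,2-dichlorovinyl ether | Cl/C=C(/Cl)OCc1ccccc1 | intermediate
11 | benzyl chloroethynyl ether | ClC#COCc1ccccc1 | intermediate
12 | lithium (benzyloxy)acetylide | [Li]C#COCc1ccccc1 | intermediate
13 | benzyl ethynyl ether | C#COCc1ccccc1 | intermediate
14 | [(7-methoxy-2-oxo-2H-chromen-8-yl)oxy]ketene | O=C=COc1c(OC)ccc2ccc(=O)oc12 | intermediate
15 | 3-(benzyloxy)-4-[(7-methoxy-2-oxo-2H-chromen-8-yl)oxy]cyclobut-2-en-1-one (racemic) | O=C1C=C(OCc2ccccc2)C1Oc1c(OC)ccc2ccc(=O)oc12 | intermediate
16 | 3-phenylisoxazole | c1ccc(-c2ccon2)cc1 | starting material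
17 | lithium ethynolate | [Li+].[O-]C#C | intermediate
18 | (triisopropylsilyloxy)acetylene | C#CO[Si](C(C)C)(C(C)C)C(C)C | intermediate
19 | 3-(benzyloxy)-4-[(7-methoxy-2-oxo-2H-chromen-8-yl)oxy]buta-1,3-dien-1-one (vinylketene, enol ether geometry open) | O=C=CC(OCc1ccccc1)=COc1c(OC)ccc2ccc(=O)oc12 | intermediate
20 | 4-{1-(benzyloxy)-2-[(7-methoxy-2-oxo-2H-chromen-8-yl)oxy]ethenyl}-3-(triisopropylsilyloxy)cyclobut-2-en-1-one (racemic, enol ether geometry open) | O=C1C=C(O[Si](C(C)C)(C(C)C)C(C)C)C1C(OCc1ccccc1)=COc1c(OC)ccc2ccc(=O)oc12 | intermediate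
21 | (3E)-5-(benzyloxy)-6-[(7-methoxy-2-oxo-2H-chromen-8-yl)oxy]-3-(triisopropylsilyloxy)hexa-1,3,5-trien-1-one (dienylketene, C5=C6 geometry open) | O=C=C/C(O[Si](C(C)C)(C(C)C)C(C)C)=C\C(OCc1ccccc1)=COc1c(OC)ccc2ccc(=O)oc12 | intermediate
22 | 5-(benzyloxy)-6-[(7-methoxy-2-oxo-2H-chromen-8-yl)oxy]-3-(triisopropylsilyloxy)cyclohexa-2,4-dien-1-one (racemic) | O=C1C=C(O[Si](C(C)C)(C(C)C)C(C)C)C=C(OCc2ccccc2)C1Oc1c(OC)ccc2ccc(=O)oc12 | intermediate
23 | 8-[2-(benzyloxy)-6-hydroxy-4-(triisopropylsilyloxy)phenoxy]-7-methoxy-2H-chromen-2-one | Oc1cc(O[Si](C(C)C)(C(C)C)C(C)C)cc(OCc2ccccc2)c1Oc1c(OC)ccc2ccc(=O)oc12 | intermediate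
24 | propiolic acid | C#CC(=O)O | starting material
25 | 3-(benzyloxy)-2-[(7-methoxy-2-oxo-2H-chromen-8-yl)oxy]-5-(triisopropylsilyloxy)phenyl prop-2-ynoate | C#CC(=O)Oc1cc(O[Si](C(C)C)(C(C)C)C(C)C)cc(OCc2ccccc2)c1Oc1c(OC)ccc2ccc(=O)oc12 | intermediate
26 | 7-(benzyloxy)-8-[(7-methoxy-2-oxo-2H-chromen-8-yl)oxy]-5-(triisopropylsilyloxy)-2H-chromen-2-one | COc1ccc2ccc(=O)oc2c1Oc1c(OCc3ccccc3)cc(O[Si](C(C)C)(C(C)C)C(C)C)c2ccc(=O)oc12 | intermediate
27 | 7-(benzyloxy)-5-hydroxy-8-[(7-methoxy-2-oxo-2H-chromen-8-yl)oxy]-2H-chromen-2-one | COc1ccc2ccc(=O)oc2c1Oc1c(OCc3ccccc3)cc(O)c2ccc(=O)oc12 | intermediate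
28 | 5,7-dihydroxy-8-[(7-methoxy-2-oxo-2H-chromen-8-yl)oxy]-2H-chromen-2-one | COc1ccc2ccc(=O)oc2c1Oc1c(O)cc(O)c2ccc(=O)oc12 | target

**Count**
Total steps: 13. Longest linear sequence: 10 steps (1, 2, 3, 4, 7, 9, 10, 11, 12, 13, from daphnetin).

**Steps most likely to fail**

Step 9. The transient vinylketene 19 may dimerize or acylate phenol 23 as it forms instead of adding the alkyne, and alkyne 18 may undergo a thermal 1,3-silyl shift to a silylketene before it is captured. The fallback buys ring B as an arene and makes the diaryl ether by copper catalysis; it sets out from phenol 2 and comes back at phenol 23. Commercial 3,5-bis(benzyloxy)phenol would be silylated (TIPSCl, imidazole, DMF) to 1,3-bis(benzyloxy)-5-(triisopropylsilyloxy)benzene F1. Lithiation between the two benzyloxy groups (n-BuLi, THF, 0 °C) and quenching with I2 would give 1,3-bis(benzyloxy)-2-iodo-5-(triisopropylsilyloxy)benzene F2. Ullmann-type coupling of F2 with 2 (CuI, picolinic acid, K3PO4, DMSO, 90 °C) would give the symmetrical ether 8-[2,6-bis(benzyloxy)-4-(triisopropylsilyloxy)phenoxy]-7-methoxy-2H-chromen-2-one F3; this coupling joins two doubly ortho-substituted partners and would need forcing. Because the two benzyl ethers of F3 are equivalent, removal of one (BCl3, one equivalent, pentamethylbenzene, CH2Cl2, −78 °C) can lead only to 23, to be separated from unreacted F3 and doubly debenzylated material.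

Step 8. Ynolate 17 may be silylated on carbon (giving a silylketene) instead of on oxygen, and the volatile, acid-sensitive alkyne may be lost on isolation. The fallback uses an alkyne that already carries C4 of pyranone B; it sets out from cyclobutenone 15 and comes back at biscoumarin 26. Commercial 3,3-diethoxyprop-1-yne would be converted by the acetylide oxidation route to silyl ynol ethers (LiN(SiMe3)2; t-BuOOLi; TIPSOTf; THF, −78 to 0 °C) into 3,3-diethoxy-1-(triisopropylsilyloxy)prop-1-yne F4. The same benzannulation with 15 (toluene, 80 to 110 °C) would place the acetal carbon on C4a and give 8-[2-(benzyloxy)-5-(diethoxymethyl)-6-hydroxy-4-(triisopropylsilyloxy)phenoxy]-7-methoxy-2H-chromen-2-one F5. Mild acid (pyridinium tosylate, wet acetone) would unmask 4-(benzyloxy)-2-hydroxy-3-[(7-methoxy-2-oxo-2H-chromen-8-yl)oxy]-6-(triisopropylsilyloxy)benzaldehyde F6. Heating F6 with the Bestmann ylide Ph3P=C=C=O in toluene (O-acylation, then intramolecular Wittig reaction) would close pyranone B to 26, so steps 10 and 11 would not be needed.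

Step 7. Aryloxyketene 14 may dimerize or oligomerize faster than it adds to the ynol ether, the heat-sensitive ynol ether 13 may rearrange, and the enolizable cyclobutenone may break down under base. The fallback generates the vinylketene by 1,4-dehydrochlorination instead of by cyclobutenone opening; it sets out from phenol 2 and comes back at vinylketene 19 and hence at phenol 23. Alkylation of 2 with commercial ethyl 4-chloroacetoacetate (NaH, THF) would give ethyl 4-[(7-methoxy-2-oxo-2H-chromen-8-yl)oxy]-3-oxobutanoate F7. Mitsunobu O-benzylation of its enol (benzyl alcohol, PPh3, diisopropyl azodicarboxylate) would give ethyl (E)-3-(benzyloxy)-4-[(7-methoxy-2-oxo-2H-chromen-8-yl)oxy]but-2-enoate F8. Saponification and acidification (LiOH, aqueous THF; then HCl, which recloses the lactone) would give (E)-3-(benzyloxy)-4-[(7-methoxy-2-oxo-2H-chromen-8-yl)oxy]but-2-enoic acid F9, and oxalyl chloride would give (E)-3-(benzyloxy)-4-[(7-methoxy-2-oxo-2H-chromen-8-yl)oxy]but-2-enoyl chloride F10. Et3N would remove the γ-proton of F10 in the presence of 18 to generate 19 at room temperature, and warming to 80 °C would carry it through 20, 21 and 22 to 23.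

**Further compounds**
F1 | step 9 | 1,3-bis(benzyloxy)-5-(triisopropylsilyloxy)benzene | CC(C)[Si](Oc1cc(OCc2ccccc2)cc(OCc2ccccc2)c1)(C(C)C)C(C)C
F2 | step 9 | 1,3-bis(benzyloxy)-2-iodo-5-(triisopropylsilyloxy)benzene | CC(C)[Si](Oc1cc(OCc2ccccc2)c(I)c(OCc2ccccc2)c1)(C(C)C)C(C)C
F3 | step 9 | 8-[2,6-bis(benzyloxy)-4-(triisopropylsilyloxy)phenoxy]-7-methoxy-2H-chromen-2-one | COc1ccc2ccc(=O)oc2c1Oc1c(OCc2ccccc2)cc(O[Si](C(C)C)(C(C)C)C(C)C)cc1OCc1ccccc1
F4 | step 8 | 3,3-diethoxy-1-(triisopropylsilyloxy)prop-1-yne | CCOC(OCC)C#CO[Si](C(C)C)(C(C)C)C(C)C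
F5 | step 8 | 8-[2-(benzyloxy)-5-(diethoxymethyl)-6-hydroxy-4-(triisopropylsilyloxy)phenoxy]-7-methoxy-2H-chromen-2-one | CCOC(OCC)c1c(O)c(Oc2c(OC)ccc3ccc(=O)oc23)c(OCc2ccccc2)cc1O[Si](C(C)C)(C(C)C)C(C)C
F6 | step 8 | 4-(benzyloxy)-2-hydroxy-3-[(7-methoxy-2-oxo-2H-chromen-8-yl)oxy]-6-(triisopropylsilyloxy)benzaldehyde | O=Cc1c(O)c(Oc2c(OC)ccc3ccc(=O)oc23)c(OCc2ccccc2)cc1O[Si](C(C)C)(C(C)C)C(C)C
F7 | step 7 | ethyl 4-[(7-methoxy-2-oxo-2H-chromen-8-yl)oxy]-3-oxobutanoate | CCOC(=O)CC(=O)COc1c(OC)ccc2ccc(=O)oc12
F8 | step 7 | ethyl (E)-3-(benzyloxy)-4-[(7-methoxy-2-oxo-2H-chromen-8-yl)oxy]but-2-enoate | CCOC(=O)/C=C(/OCc1ccccc1)COc1c(OC)ccc2ccc(=O)oc12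
F9 | step 7 | (E)-3-(benzyloxy)-4-[(7-methoxy-2-oxo-2H-chromen-8-yl)oxy]but-2-enoic acid | OC(=O)/C=C(/OCc1ccccc1)COc1c(OC)ccc2ccc(=O)oc12
F10 | step 7 | (E)-3-(benzyloxy)-4-[(7-methoxy-2-oxo-2H-chromen-8-yl)oxy]but-2-enoyl chloride | ClC(=O)/C=C(/OCc1ccccc1)COc1c(OC)ccc2ccc(=O)oc12
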